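**Plan**

- Ring numbering: C1 (acyloxy carbon), C2, C3=C4 (methyl on C4), C5 (carries C7H2–O–coumarin), C6 (CMe2). Retrosynthetic cuts in order: the C7–O(aryl) ether, the C1–O acyl bond, the C3=C4 alkene (back to a C4 tertiary carbinol), ring bond C4–C5, chain bond C2–C3.
- Enabling feature: the oxygen on C1 and carbon C7 on C5 are cis and 1,3 to each other across C6, so O–C1–C6–C5–C7 can be tied into a five-membered γ-lactone (C7 as carboxyl carbon) that the target lacks. C5 then is a lactone α-carbon and C4–C5 an aldol bond.
- Forward: C1 is fixed by resolving a terminal epoxide. Methallyl opening joins C2–C3 and the γ-lactone ring closes first. α-Bromination and ozonolysis then arm C5 and C4.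
- SmI2 closes the carbocycle as a 6-oxabicyclo[3.2.1]octan-7-one. Dehydration, reductive lactone opening, then O-silylation, acylation, desilylation and aryl ether formation finish; the coumarin ring is bought.
- Stereochemistry: C1 from the hydrolytic kinetic resolution; C5 from the lactone tether (only the cis-bridged closure can form, and the bridgehead cannot epimerise); the ester α-carbon from purchased (R)-2-methylbutanoic acid.

Key step: step 6

Remark (sense of the resolution): for alkyl-substituted terminal oxiranes the (S,S)-cobalt–salen catalyst is taken to hydrolyse the (R)-epoxide and leave the (S)-epoxide; this would be confirmed on a first batch by Mosher ester analysis of a ring-opened sample, and the catalyst antipode used if needed.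

Remark (purchased materials): the methallyl Grignard reagent is bought as its THF solution (otherwise made from 3-chloro-2-methylprop-1-ene and magnesium), and (R)-2-methylbutanoic acid is bought as the single enantiomer.

**Route**

Step 1
Reactants: 1 ethyl 3,3-dimethylpent-4-enoate
Product: 2 ethyl 3-methyl-3-(oxiran-2-yl)butanoate (racemic)
Conditions: mCPBA, NaHCO3, CH2Cl2, 0 °C → rt
Reagents that add atoms: mCPBA, O=C(OO)c1cccc(Cl)c1
Why: Prilezhaev epoxidation of the only alkene by the peracid, with the ester inert; the racemate is intended because the centre is resolved in step 2.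

Step 2
Reactants: 2 ethyl 3-methyl-3-(oxiran-2-yl)butanoate (racemic)
Product: 3 ethyl 3-methyl-3-[(2S)-oxiran-2-yl]butanoate
Conditions: (S,S)-(salen)Co(III)OAc (2 mol%), H2O (0.55 equiv), THF, 0 °C → rt
Reagents that add atoms: none
Why: Jacobsen hydrolytic kinetic resolution, in which the chiral cobalt–salen catalyst hydrolyses the (R)-epoxide selectively so that the unreacted (S)-epoxide, whose stereocentre becomes C1 of the target, is recovered; tert-alkyl oxiranes are established substrates.

Step 3
Reactants: 3 ethyl 3-methyl-3-[(2S)-oxiran-2-yl]butanoate; 4 2-methylallylmagnesium chloride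
Product: 6 (5R)-4,4-dimethyl-5-(3-methylbut-3-en-1-yl)dihydrofuran-2(3H)-one, via hydroxy ester 5 (not isolated)
Conditions: CuI (10 mol%), THF, −40 °C, slow addition of 4; aq NH4Cl; then PPTS (cat.), toluene, 60 °C
Reagents that add atoms: none
Why: copper-catalysed SN2 opening of the terminal epoxide at its unsubstituted carbon by the allylic Grignard reagent (kept at low standing concentration beside the neopentyl-shielded ester) leaves the stereocentre untouched, and the gem-dimethyl group then drives acid-catalysed γ-lactonisation; the descriptor changes from S to R only through the CIP priorities.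

Step 4
Reactants: 6 (5R)-4,4-dimethyl-5-(3-methylbut-3-en-1-yl)dihydrofuran-2(3H)-one
Product: 8 (5R)-3-bromo-4,4-dimethyl-5-(3-methylbut-3-en-1-yl)dihydrofuran-2(3H)-one (both C3 epimers), via silyl ketene acetal 7 (not isolated)
Conditions: LDA, TMSCl, THF, −78 °C; then NBS, −78 → 0 °C
Reagents that add atoms: N-bromosuccinimide, O=C1CCC(=O)N1Br
Why: α-bromination of a lactone through its silyl ketene acetal, which reacts with NBS at −78 °C far faster than the 1,1-disubstituted alkene; the only α-position is brominated, no β-hydrogen is available for elimination, and the epimer ratio at C3 is irrelevant because this carbon becomes an enolate in step 6.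

Step 5
Reactants: 8 (5R)-3-bromo-4,4-dimethyl-5-(3-methylbut-3-en-1-yl)dihydrofuran-2(3H)-one
Product: 10 (5R)-3-bromo-4,4-dimethyl-5-(3-oxobutyl)dihydrofuran-2(3H)-one (both C3 epimers), via secondary ozonide 9 (not isolated)
Conditions: O3, CH2Cl2, −78 °C; then Me2S, −78 °C → rt
Reagents that add atoms: ozone, [O-][O+]=O
Why: ozonolysis with reductive work-up turns the 1,1-disubstituted alkene into the methyl ketone, while the secondary bromide next to a quaternary carbon is inert to ozone and too hindered for substitution by dimethyl sulfide.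

Step 6
Reactants: 10 (5R)-3-bromo-4,4-dimethyl-5-(3-oxobutyl)dihydrofuran-2(3H)-one
Product: 12 (1R,5R)-2-hydroxy-2,8,8-trimethyl-6-oxabicyclo[3.2.1]octan-7-one (C2 carbinol epimers), via samarium(III) enolate 11 (not isolated)
Conditions: SmI2 (2.5 equiv), THF, −78 → −20 °C, slow addition of 10 at high dilution; quench with cold 0.1 M HCl
Reagents that add atoms: none
Why: Two single-electron transfers from SmI2 cleave the C–Br bond and give the samarium(III) enolate 11 only at the lactone α-carbon (future C5), while the more acidic methyl ketone is never enolised; the oxophilic metal then binds the ketone and the enolate carbon adds to it through a chelated aldol transition state. The closest known reaction type is the SmI2-promoted intramolecular Reformatsky reaction of α-halo esters and lactones with ketones. The six-membered carbocycle closes in a 6-(enolexo)-exo-trig mode by forming C4–C5, which at the same time creates the 6-oxabicyclo[3.2.1]octan-7-one. The new bridgehead centre (C5 of the target) is controlled by the resolved C1 centre, because the three-atom tether hangs from one face of the lactone and can reach the planar enolate carbon only on that face, so only the cis-bridged bicycle can form; the second new centre, the C4 carbinol, is set by the chelate but is removed in step 7. The step needs reduction of the bromide in preference to the ketone (α-bromo esters are reduced by SmI2 at −78 °C without HMPA, unactivated ketones are not), cyclisation in preference to intermolecular aldol addition or enolate protonation (slow addition into excess SmI2, high dilution, dry THF), and a cold quench to forestall retro-aldol cleavage.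

Step 7
Reactants: 12 (1R,5R)-2-hydroxy-2,8,8-trimethyl-6-oxabicyclo[3.2.1]octan-7-one
Product: 13 (1S,5R)-2,8,8-trimethyl-6-oxabicyclo[3.2.1]oct-2-en-7-one
Conditions: p-TsOH·H2O (cat.), toluene, reflux, Dean–Stark
Reagents that add atoms: none
Why: acid-catalysed E1 dehydration of the tertiary carbinol under thermodynamic control, in which proton loss toward the bridgehead is excluded by Bredt's rule and equilibration through the tertiary cation funnels any exocyclic methylene isomer to the more stable trisubstituted ring alkene (C3=C4 of the target); the bridgehead descriptor changes from R to S only through the CIP priorities.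

Step 8
Reactants: 13 (1S,5R)-2,8,8-trimethyl-6-oxabicyclo[3.2.1]oct-2-en-7-one
Product: 14 (1R,5S)-5-(hydroxymethyl)-4,6,6-trimethylcyclohex-3-en-1-ol
Conditions: LiAlH4, THF, 0 °C → rt; Fieser work-up
Reagents that add atoms: none
Why: hydride reduction of the lactone cleaves the acyl–oxygen bond, so the C1–O configuration is retained and the cis diol results, while the isolated alkene is inert and the former bridgehead carbon is not epimerised.

Step 9
Reactants: 14 (1R,5S)-5-(hydroxymethyl)-4,6,6-trimethylcyclohex-3-en-1-ol
Product: 15 (1R,5S)-5-{[(tert-butyldimethylsilyl)oxy]methyl}-4,6,6-trimethylcyclohex-3-en-1-ol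
Conditions: TBSCl (1.05 equiv), imidazole, CH2Cl2, 0 °C
Reagents that add atoms: tert-butyldimethylsilyl chloride, CC(C)(C)[Si](C)(C)Cl
Why: chemoselective silylation of the primary hydroxyl over the secondary hydroxyl flanked by the quaternary carbon; differentiating the cis 1,4-diol here avoids its closure to a bicyclic ether when C7 is later activated.

Step 10
Reactants: 15 (1R,5S)-5-{[(tert-butyldimethylsilyl)oxy]methyl}-4,6,6-trimethylcyclohex-3-en-1-ol; 16 (R)-2-methylbutanoic acid
Product: 17 (1R,5S)-5-{[(tert-butyldimethylsilyl)oxy]methyl}-4,6,6-trimethylcyclohex-3-en-1-yl (2R)-2-methylbutanoate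
Conditions: DCC, DMAP (cat.), CH2Cl2, 0 °C → rt
Reagents that add atoms: none
Why: Steglich esterification (carbodiimide activation, DMAP acyl transfer) acylates the hindered secondary alcohol with retention at C1, since no C–O bond at the ring is broken, and under conditions that do not deprotonate the α-stereocentre of the acid.

Step 11
Reactants: 17 (1R,5S)-5-{[(tert-butyldimethylsilyl)oxy]methyl}-4,6,6-trimethylcyclohex-3-en-1-yl (2R)-2-methylbutanoate
Product: 18 (1R,5S)-5-(hydroxymethyl)-4,6,6-trimethylcyclohex-3-en-1-yl (2R)-2-methylbutanoate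
Conditions: HF·pyridine, THF, 0 °C → rt
Reagents that add atoms: none
Why: fluoride-mediated desilylation under mildly acidic conditions frees the primary alcohol without ester cleavage and without the 1,4-acyl migration that a basic fluoride source could promote.

Step 12
Reactants: 18 (1R,5S)-5-(hydroxymethyl)-4,6,6-trimethylcyclohex-3-en-1-yl (2R)-2-methylbutanoate; 19 umbelliferone (7-hydroxycoumarin)
Product: 20 (1R,5S)-4,6,6-trimethyl-5-{[(2-oxo-2H-chromen-7-yl)oxy]methyl}cyclohex-3-en-1-yl (2R)-2-methylbutanoate
Conditions: PPh3, DIAD, THF, 0 °C → rt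
Reagents that add atoms: none
Why: Mitsunobu etherification, in which the primary alcohol is activated as its alkoxyphosphonium ion and displaced by the acidic coumarin phenol in an SN2 reaction at the achiral CH2, so that no stereocentre is touched and the ester and coumarin lactone survive the neutral conditions.

**Compound list**

1 | ethyl 3,3-dimethylpent-4-enoate | CCOC(=O)CC(C)(C)C=C | starting material
2 | ethyl 3-methyl-3-(oxiran-2-yl)butanoate (racemic) | CCOC(=O)CC(C)(C)C1CO1 | intermediate
3 | ethyl 3-methyl-3-[(2S)-oxiran-2-yl]butanoate | CCOC(=O)CC(C)(C)[C@H]1CO1 | intermediate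
4 | 2-methylallylmagnesium chloride (THF solution) | CC(=C)C[Mg]Cl | starting material
5 | ethyl (4R)-4-hydroxy-3,3,7-trimethyloct-7-enoate | CCOC(=O)CC(C)(C)[C@H](O)CCC(C)=C | intermediate (not isolated)
6 | (5R)-4,4-dimethyl-5-(3-methylbut-3-en-1-yl)dihydrofuran-2(3H)-one | CC(=C)CC[C@H]1OC(=O)CC1(C)C | intermediate
7 | {[(5R)-4,4-dimethyl-5-(3-methylbut-3-en-1-yl)-4,5-dihydrofuran-2-yl]oxy}trimethylsilane | CC(=C)CC[C@H]1OC(O[Si](C)(C)C)=CC1(C)C | intermediate (not isolated)
8 | (5R)-3-bromo-4,4-dimethyl-5-(3-methylbut-3-en-1-yl)dihydrofuran-2(3H)-one (C3 epimers) | CC(=C)CC[C@H]1OC(=O)C(Br)C1(C)C | intermediate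
9 | (5R)-3-bromo-4,4-dimethyl-5-[2-(3-methyl-1,2,4-trioxolan-3-yl)ethyl]dihydrofuran-2(3H)-one (secondary ozonide of 8) | CC1(CC[C@H]2OC(=O)C(Br)C2(C)C)OCOO1 | intermediate (not isolated)
10 | (5R)-3-bromo-4,4-dimethyl-5-(3-oxobutyl)dihydrofuran-2(3H)-one (C3 epimers) | CC(=O)CC[C@H]1OC(=O)C(Br)C1(C)C | intermediate
11 | {[(5R)-4,4-dimethyl-5-(3-oxobutyl)-4,5-dihydrofuran-2-yl]oxy}diiodosamarium (samarium(III) enolate of 10) | CC(=O)CC[C@H]1OC(O[Sm](I)I)=CC1(C)C | intermediate (not isolated)
12 | (1R,5R)-2-hydroxy-2,8,8-trimethyl-6-oxabicyclo[3.2.1]octan-7-one (C2 epimers) | O=C2O[C@@H]1CCC(C)(O)[C@H]2C1(C)C | intermediate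
13 | (1S,5R)-2,8,8-trimethyl-6-oxabicyclo[3.2.1]oct-2-en-7-one | O=C2O[C@@H]1CC=C(C)[C@H]2C1(C)C | intermediate
14 | (1R,5S)-5-(hydroxymethyl)-4,6,6-trimethylcyclohex-3-en-1-ol | O[C@@H]1CC=C(C)[C@H](CO)C1(C)C | intermediate
15 | (1R,5S)-5-{[(tert-butyldimethylsilyl)oxy]methyl}-4,6,6-trimethylcyclohex-3-en-1-ol | O[C@@H]1CC=C(C)[C@H](CO[Si](C)(C)C(C)(C)C)C1(C)C | intermediate
16 | (R)-2-methylbutanoic acid | CC[C@@H](C)C(=O)O | starting material
17 | (1R,5S)-5-{[(tert-butyldimethylsilyl)oxy]methyl}-4,6,6-trimethylcyclohex-3-en-1-yl (2R)-2-methylbutanoate | CC[C@@H](C)C(=O)O[C@@H]1CC=C(C)[C@H](CO[Si](C)(C)C(C)(C)C)C1(C)C | intermediate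
18 | (1R,5S)-5-(hydroxymethyl)-4,6,6-trimethylcyclohex-3-en-1-yl (2R)-2-methylbutanoate | CC[C@@H](C)C(=O)O[C@@H]1CC=C(C)[C@H](CO)C1(C)C | intermediate
19 | umbelliferone (7-hydroxy-2H-chromen-2-one) | O=c1ccc2ccc(O)cc2o1 | starting material
20 | (1R,5S)-4,6,6-trimethyl-5-{[(2-oxo-2H-chromen-7-yl)oxy]methyl}cyclohex-3-en-1-yl (2R)-2-methylbutanoate | CC[C@@H](C)C(=O)O[C@@H]1CC=C(C)[C@H](COc2ccc3ccc(=O)oc3c2)C1(C)C | target

**Step count and risks**

Total step count: 12. Longest linear sequence: 12 steps (1 → 20); compounds 4, 16 and 19 are purchased and enter directly.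

Steps most likely to fail:

1. Step 6. The samarium enolate may be protonated before it cyclises (plain reductive debromination), or the congested aldolate may revert by retro-aldol cleavage. The fallback forms the same C4–C5 bond and the same bicycle by a cationic Mukaiyama-type closure. It sets out from 6. Ozonolysis (O3, CH2Cl2, −78 °C; Me2S) would pass through the ozonide (5R)-4,4-dimethyl-5-[2-(3-methyl-1,2,4-trioxolan-3-yl)ethyl]dihydrofuran-2(3H)-one F1 to the keto lactone (5R)-4,4-dimethyl-5-(3-oxobutyl)dihydrofuran-2(3H)-one F2. Ketalisation (HC(OMe)3, MeOH, PPTS) would give (5R)-5-(3,3-dimethoxybutyl)-4,4-dimethyldihydrofuran-2(3H)-one F3. LDA/TMSCl at −78 °C would give the silyl ketene acetal {[(5R)-5-(3,3-dimethoxybutyl)-4,4-dimethyl-4,5-dihydrofuran-2-yl]oxy}trimethylsilane F4. Catalytic TMSOTf in CH2Cl2 at −78 °C should ionise the ketal and let the ketene acetal add to the oxocarbenium ion, giving (1R,5R)-2-methoxy-2,8,8-trimethyl-6-oxabicyclo[3.2.1]octan-7-one F5. Loss of methanol with p-TsOH in hot toluene comes back to the route at 13.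

2. Step 7. Proton loss from the cation may go toward the methyl group (exocyclic alkene), or ionisation next to the electron-poor lactone carbon may be so slow that prolonged heating degrades the material. The fallback separates elimination from positional control and sets out from 12. SOCl2/pyridine at 0 °C (elimination through the chlorosulfite) should give 13 mixed with the exocyclic isomer (1S,5R)-8,8-dimethyl-2-methylidene-6-oxabicyclo[3.2.1]octan-7-one F6. Catalytic RhCl3·3H2O in ethanol at 80 °C would then isomerise F6 into the ring. The bridgehead stops migration in one direction and the trisubstituted alkene is the thermodynamic sink, so the fallback returns at 13.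

3. Step 3. The allylic Grignard reagent may add to the ester (or to the lactone once it forms) in competition with epoxide opening. The fallback forms the C2–C3 bond by a radical reaction that ignores carbonyl groups and sets out from 2. Resolution with the (R,R)-cobalt–salen catalyst and 0.45 equiv of water would hydrolyse the wanted (S)-epoxide to ethyl (4S)-4,5-dihydroxy-3,3-dimethylpentanoate F7. F7 would lactonise (PPTS, toluene) to (5S)-5-(hydroxymethyl)-4,4-dimethyldihydrofuran-2(3H)-one F8. I2/PPh3/imidazole would give (5S)-5-(iodomethyl)-4,4-dimethyldihydrofuran-2(3H)-one F9. Keck radical allylation with tributyl(2-methylallyl)stannane and AIBN in benzene at 80 °C returns to the route at 6.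

**Further compounds**

F1 | step 6 | (5R)-4,4-dimethyl-5-[2-(3-methyl-1,2,4-trioxolan-3-yl)ethyl]dihydrofuran-2(3H)-one | CC1(CC[C@H]2OC(=O)CC2(C)C)OCOO1
F2 | step 6 | (5R)-4,4-dimethyl-5-(3-oxobutyl)dihydrofuran-2(3H)-one | CC(=O)CC[C@H]1OC(=O)CC1(C)C
F3 | step 6 | (5R)-5-(3,3-dimethoxybutyl)-4,4-dimethyldihydrofuran-2(3H)-one | COC(C)(OC)CC[C@H]1OC(=O)CC1(C)C
F4 | step 6 | {[(5R)-5-(3,3-dimethoxybutyl)-4,4-dimethyl-4,5-dihydrofuran-2-yl]oxy}trimethylsilane | COC(C)(OC)CC[C@H]1OC(O[Si](C)(C)C)=CC1(C)C
F5 | step 6 | (1R,5R)-2-methoxy-2,8,8-trimethyl-6-oxabicyclo[3.2.1]octan-7-one (C2 epimers) | O=C2O[C@@H]1CCC(C)(OC)[C@H]2C1(C)C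
F6 | step 7 | (1S,5R)-8,8-dimethyl-2-methylidene-6-oxabicyclo[3.2.1]octan-7-one | O=C2O[C@@H]1CCC(=C)[C@H]2C1(C)C
F7 | step 3 | ethyl (4S)-4,5-dihydroxy-3,3-dimethylpentanoate | CCOC(=O)CC(C)(C)[C@H](O)CO
F8 | step 3 | (5S)-5-(hydroxymethyl)-4,4-dimethyldihydrofuran-2(3H)-one | OC[C@H]1OC(=O)CC1(C)C
F9 | step 3 | (5S)-5-(iodomethyl)-4,4-dimethyldihydrofuran-2(3H)-one | IC[C@H]1OC(=O)CC1(C)C
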